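(The readings are calculated on assumed constants; the scatter is artificial.)

A small charge of initiator, 10 mM against 1.0 M of free monomer, caps the chains if each initiator begins one. This reckoning assumes so, because Monday's flask, with less transfer agent, holds 18.7% in chains at 40.0 h against Sunday's 13.0%, which fits an agent that ends chains and begins none.

| setting | Monday's | Sunday's | south-east | east |
|---|---|---|---|---|
| free monomer | 1 M | 1 M | 1.0 M | 1.0 M |
| transfer agent | 0.20 M | 0.45 M | 0.300 M | 0.300 M |
| initiator | 10 mM | 10 mM | 10 mM | 10 mM |
| remark | run made earlier | run made earlier |  |  |
| time |  |  | 40 h | 10 h |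

| run | time / h | monomer in chains / % | free monomer / % |
|---|---|---|---|
| Monday's | 3.00 | 1.3 | 94.1 |
| Monday's | 5.00 | 2.6 | 89.9 |
| Monday's | 8.00 | 5.1 | 83.2 |
| Monday's | 15.0 | 9.8 | 70.2 |
| Monday's | 25.0 | 14.6 | 55.9 |
| Monday's | 40.0 | 18.7 | 40.8 |
| Sunday's | 6.00 | 3.2 | 88.1 |
| Sunday's | 12.0 | 7.3 | 76.8 |
| Sunday's | 20.0 | 9.8 | 64.9 |
| Sunday's | 25.0 | 11.3 | 58.2 |
| Sunday's | 30.0 | 12.0 | 53.9 |
| Sunday's | 40.0 | 13.0 | 45.2 |

(each reading ± 0.3 percentage points)

- the average divides the monomer in chains by the number of chains begun, living and dead together
- the earlier runs do not show the number of chains; that part of a forecast is a guess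

- which of the two ends with the longer chains by the average number of monomer units in a chain (chains begun, living or dead) ("neither" if they lie within 10%) (south-east / east / neither)
- average number of monomer units in a chain (chains begun, living or dead) at the end, south-east
- average number of monomer units in a chain (chains begun, living or dead) at the end, east

South-east's agent charge lies 0.400 of the way from Monday's to Sunday's, so it should hold 16.4% in chains at 40 h, or 16.4 monomer units per initiator charged. This ratio of monomer in chains to initiator charged, the chain load n, gives the number-average length, on that assumption, when divided by the fraction of initiator used. At 10 h, straight lines between the readings give about 6.44% for Monday's run and 5.93% for Sunday's, so east should hold 6.24% in chains, with n = 6.24. One number is not quite enough: on this reckoning east can pass south-east only if under 0.380 of its initiator is used by then, and Monday's readings, which gain less per hour from 8.00 h to 15.0 h than from 5.00 h to 8.00 h, speak against that. This reckoning therefore picks south-east.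

The forecast differs, choosing east, with 13 (5 to 30) for south-east and 18 (7 to 40) for east: “Chains keep starting while incorporation fades, so the average falls with time.”

The flasks give 16.2 for south-east and 7.48 for east, so south-east is longer.

    free monomer + initiator → living end + monomer in chains (k = 5.70 × 10⁻⁵ /M/s)
    free monomer + living end → monomer in chains + living end, rate k2*[living end]*[free monomer] (k = 3.70 × 10⁻⁴ /M/s)
    living end + transfer agent → dead chain (kL = 4.60 × 10⁻⁵ /M/s)
    free monomer → uncatalysed product (k = 4.30 × 10⁻⁶ /s)

East stopped at 10.0 h with 16% of its initiator left, so its n of 6.24 over the 84.0% used gives 7.43. South-east ran on until 0.43% of its initiator stood, while living ends kept adding free monomer to chains, and its length of 16.2 stands beside its n of 16.4. A neighbour of south-east charged with 0.025 M of initiator kept 0.99% of it and held 34.9% in chains, so n = 14.0, with a simulated length of 14.1.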